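All runs are calculated for substances that don't exist; scatter was added.

At 5.00 min the east run, which is this very flask followed so far, lets us close a ledger on the L charged.

- east: L 0.050 M; Z 0.50 equiv; Q 1 equiv; the very flask that is asked about, followed so far
- flask: L 0.050 M; Z 0.500 equiv; Q 1.00 equiv; time 15 min

- east (time / min: E / %, X / %, L / %): 0.333: 8.1, 0.8, 76.6; 0.667: 13.2, 0, 61.6; 1.00: 16.8, 0.6, 52.5; 1.50: 19.6, 0, 41.7; 2.50: 24.3, 0.1, 31.0; 5.00: 26.3, 0, 19.2

(readings scatter by 0.5 percentage points)

- percentages count the L that a species holds: one J counts as two
- reactions considered so far: L + Z <-> Q + E; E + Z <-> Q + G; G + Z <-> Q + X; 2 L -> J; Q + X -> D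

* equivalents of Z to L, everything else as given, that leave most E at 15 min
* the amount of E then, in percent of the L charged
* the amount of E with the amounts as given

L holds 19.2 % and E 26.3 %, while X reads 0 %, so 54.5 % lies outside what was read. Each E took one Z, which leaves at most 23.7 % of Z, in percent of the L charged. G, which was not read, takes two Z each, so it can hold at most 11.8 % of that missing entry, and, within the scatter of the readings, at least 42.7 % is J.

We book G as none, an assumption of ours, which puts Q at 126 %. Then E times Q over L times Z reads 7.30, and we call this the exchange quotient Γ, the reaction quotient of the first exchange. The same sum gave 3.79 at 2.50 min, so Γ was still rising. If Γ comes to rest, an assumption of ours, E follows L down. We therefore expect E at 15 min to lie under 26.3 %, and the best charge of Z to lie above 0.500 equiv, since at a given Γ and Q more Z raises E over L.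

The forecast gives 22 % (18 % to 27 %) as charged, and 36 % (29 % to 47 %) at 1 equiv (0.7 equiv to 1.6 equiv). Of the levelling of E it says: “Two pictures explain this about equally well”.

The flask gives 23.4 % as charged, and 41.9 % at 1.75 equiv.

    L + Z ⇌ Q + E (K = 9.60, k = 0.207 /M/s)
    E + Z ⇌ Q + G (K = 0.194, k = 0.0954 /M/s)
    G + Z ⇌ Q + X (K = 0.530, k = 0.404 /M/s)
    2 L → J (k = 0.0975 /M/s)
    Q + X → D (k = 0.179 /M/s)

At 15.0 min this flask holds L 10.9 %, with Z 46.0 % and Q 126 % of their own charges, so Γ stands at 11.9, while the neighbour flask with 0.200 equiv of Z holds half the E at a Γ of 12.9. In this flask the loss of L to J ran at 1.5 times the forward exchange at 1.10 min, more than the 0.44 times at 15.0 min, when J held 64.3 %.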